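The runs were computed from invented constants; noise was put on by code.

I took the fraction left. Mirror-image substrates met a single-handed free catalyst, and I wanted the excess in what remained after 15 h.

| flask | left-handed substrate | right-handed substrate | gas | precatalyst | remark | time |
|---|---|---|---|---|---|---|
| eta | 0.29 M | 0.29 M | 140 mM (held) | 2.5 mM | run made earlier |  |
| theta | 0.29 M | 0.29 M | 140 mM (held) | 6.5 mM | run made earlier |  |
| noon | 0.29 M | 0.29 M | 140 mM (held) | 2.9 mM |  | 15 h |
| autumn | 0.29 M | 0.29 M | 140 mM (held) | 8.0 mM |  | 15 h |

| run | time / h | right-handed substrate / % | left-handed substrate / % |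
|---|---|---|---|
| eta | 0.667 | 49.9 | 49.4 |
| eta | 1.33 | 49.5 | 50.1 |
| eta | 3.00 | 50.0 | 50.0 |
| eta | 8.00 | 48.2 | 47.0 |
| theta | 1.00 | 49.7 | 50.9 |
| theta | 2.50 | 49.9 | 49.5 |
| theta | 5.00 | 48.9 | 47.6 |
| theta | 8.00 | 46.2 | 43.6 |

(each reading ± 0.3 percentage points)

- free catalyst is single-handed; left-handed substrate and right-handed substrate are mirror images of each other, charged as a racemate, each of them at the stated concentration
- at the start none of the gas is in solution
- an excess is the difference of the two amounts in percent of their sum
- an excess is below zero if the other one leads

* the winner by excess of right-handed substrate over left-handed substrate among what is left of the two; "neither" if no more than 2 percentage points parts them (noon / autumn / neither)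
* excess of right-handed substrate over left-handed substrate among what is left of the two at the end, noon
* excess of right-handed substrate over left-handed substrate among what is left of the two at the end, autumn

The eta readings at 3.00 h, 50.0% and 50.0%, showed no measurable loss, and left-handed substrate fell faster afterwards. I used s, which read 1.73 in the theta run at 8.00 h: the selectivity factor, the logarithm of the fraction of left-handed substrate left divided by that of right-handed substrate left. If r is the right-handed fraction left, the left-handed fraction is r^s and the excess is (r − r^s)/(r + r^s).

For the bracket, I raised the right-handed fraction left at 8.00 h to a power, taking eta for noon and theta for autumn and assuming proportion to c(precatalyst). A sharp lag and then a steady rate gave the lower bound, a power of 2.40 times the ratio of c(precatalyst). Growth with time squared gave the upper bound, 3.52 times that ratio. Noon came to 3.74% to 5.47%, and autumn to 8.53% to 12.5%. These rest on readings with a scatter of 0.3 percentage points. The autumn floor still cleared the noon ceiling by 3.1 points, more than the margin.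

The forecast said autumn, with 5% and 11.5%, on “I take s ≈ 1.8.” Both excesses stood inside my brackets .

    free catalyst + right-handed substrate ⇌ catalyst intermediate B (K = 8.40 M⁻¹, k = 3700 M⁻¹ h⁻¹)
    reagent + catalyst intermediate A → free catalyst + left-handed product (k = 210 M⁻¹ h⁻¹)
    gas ⇌ reagent, rate k3*(csat - [reagent]) (kL = 0.270 h⁻¹)
    reagent + catalyst intermediate B → free catalyst + right-handed product (k = 69.0 M⁻¹ h⁻¹)
    free catalyst + left-handed substrate ⇌ catalyst intermediate A (K = 5.40 M⁻¹, k = 1400 M⁻¹ h⁻¹)
    left-handed product ⇌ right-handed product (k = 0.370 h⁻¹)
    precatalyst ⇌ free catalyst (K = 2.10, k = 0.0380 h⁻¹)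

The flask gave autumn: 5.39% in noon, inside its bracket , and 12.7% in autumn, above its ceiling. Turning left-handed product into right-handed product made no difference to the autumn excess. From the 74% of right-handed substrate left in autumn, s gives 58.8% of left-handed substrate, and the flask held 57%. In a neighbour flask, autumn with 0.020 M of precatalyst, 56% of right-handed substrate left gives 36.7%, and that flask held 34%.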